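- Work out the rate of E first and leave aside what stands in the flask: that was how I took up these flasks.

in all of them: G 2.5 mM (held)
- spring: Q 2.5 mM (in portions, 4); run made earlier; portions every 80 min
- dawn: Q 59 mM (in portions, 4); run made earlier; portions every 80 min
- east: Q 5.0 mM (in portions, 4); the portions of Q follow each other after 80 min, the first at the start; time 12 h
- south-east: Q 20 mM (in portions, 4); the portions of Q follow each other after 80 min, the first at the start; time 12 h
- north: Q 10 mM (in portions, 4); the portions of Q follow each other after 150 min, the first at the start; time 12 h
- north-west: Q 5.0 mM (in portions, 4); the portions of Q follow each other after 250 min, the first at the start; time 12 h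
- south: Q 80 mM (in portions, 4); the portions of Q follow each other after 300 min, the first at the start; time 12 h
- south-west: Q 40 mM (in portions, 4); the portions of Q follow each other after 80 min, the first at the start; time 12 h

| run | time / h | E / % |
|---|---|---|
| spring | 2.00 | 0.7 |
| spring | 4.00 | 2.2 |
| spring | 6.00 | 10.6 |
| spring | 8.00 | 22.5 |
| spring | 10.0 | 35.1 |
| spring | 12.0 | 48.4 |
| dawn | 1.00 | 0 |
| dawn | 1.50 | 0.1 |
| dawn | 2.50 | 0.5 |
| dawn | 4.00 | 1.3 |
| dawn | 8.00 | 3.7 |
| dawn | 12.0 | 5.4 |

(standard deviation of a reading: 0.5 percentage points)

- at the start none of D is dissolved
- steps that have been proposed: Q -> Z; D -> L; Z + L -> E; D -> X; G <-> D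
- percentages count the whole charge, also what has not yet gone in

* all flasks from highest to lowest amount of E, in percent of the Q charged, at 12 h (east / south-east / north / north-west / south / south-west)
* the amount of E, in percent of the Q charged of the flask you put first, at 12 h
* the amount of E, in percent of the Q charged of the flask you put last, at 12 h

- The dawn run made E at 0.192 mM h⁻¹ up to 4.00 h and at 0.302 mM h⁻¹ from then to 12.0 h, so the slow start cut the rate by a factor 0.636 in that first stretch.
- I replaced the curve by 0.266 mM h⁻¹: the mean rate of E at ample Q, the E of the last dawn reading divided by its time. Against the late rate, this mean stood at a factor 0.881. Taking the late rate instead overstates this mean by 13.9%. The mean is a reading, since 5.4% carries a scatter of 0.5 percentage points.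
- The spring run, read the same way, gave a mean of 0.101 mM h⁻¹. The dawn charge was 23.6 times the spring charge, but its mean rate was 2.63 times the spring mean, far less than the charge alone suggests. That fits the proposed steps, for E needs L, and the step that makes L has no Q in it. I therefore took this mean as my estimate of a ceiling on the mean rate over 12.0 h at this held G, though the late dawn rate itself stood higher.
- Over 12 h the ceiling gave 3.98% for south, 7.97% for south-west, 15.9% for south-east, 31.9% for north and 63.7% for east and north-west.
- For east, twice the spring mean is 0.202 mM h⁻¹, below the ceiling, so I expected east a little under the spring 48.4%. North-west has the same ceiling, but its last portion comes at 12.5 h, after the reading, so I put it behind east. Its ceiling stood above that of north, so I kept it ahead of north.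
- The forecast gave east > north-west > north > south-east > south-west > south, with 46% first and 3.9% last, the lower flasks “capped by L”.
- The flasks gave east > north-west > north > south-east > south-west > south, with 39.0% for east and 3.73% for south.

    Q → Z (k = 0.190 h⁻¹)
    D → L (k = 0.170 h⁻¹)
    Z + L → E (k = 96.0 M⁻¹ h⁻¹)
    D → X (k = 4.20 h⁻¹)
    G ⇌ D, rate k5*(csat - [D]) (kL = 6.70 h⁻¹)

- In the south flask Q went over to Z, which stood at 45.0% of the charge at 12.0 h, while [D] stood at 1.51 mM at 6.00 h and 1.51 mM at 12.0 h, and D went to X 25 times as fast as to L at 5.93 h. [L], the limiting reagent there, stood at 0.0771 mM at 12.0 h, far under the 36.0 mM of Z, and E came at a mean of 0.249 mM h⁻¹ against my 0.266 mM h⁻¹. Read at 50 h, south held 16.0% of E, and the mean rate gives 16.6%.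

(All runs were computed with constants of no real substance; noise was put on by code.)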